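**Plan (labdane numbering throughout, also for the open-chain precursors)**

1. Retrosynthesis: first the C7–O bond (allylic oxidation) and the C13=C14 bond (Horner–Wadsworth–Emmons) are cut, then the C4–CH3 bond together with a C3 oxygen helper, then the C4–C5 and C9–C10 bonds in one oxidative radical bicyclisation, last the C1–C2 bond between an acetoacetate and a geranylacetone-derived bromide.
2. Enabling feature: rings A and B form a trans-decalin with quaternary C10 between the C5 and C9 methines, an exocyclic C8=C17 methylene and the C19 ester on C4 next to C3. This is a chair–chair folded E,E-1,5-diene (C5=C10, C8=C9) that a C3-keto C19-ester radical at C4 can zip up, ending by loss of H from C17 as in the biosynthesis of the labda-8(17)-enyl skeleton.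
3. Forward: geranylacetone (C1, C5–C13, C16, C17, C20) is ketalised, hydroxylated and brominated at C1 and joined to the dianion of a chiral acetoacetate (C2–C4, C19). Ring A, then ring B close in the key step.
4. After the key step the auxiliary is exchanged for methyl, the C3 oxygen is erased with methylation at C4, and the side chain and the C7 acetate are added.
5. Stereochemistry: absolute sense from the recoverable (+)-8-phenylmenthyl ester in the first ring closure; C5/C9/C10 from the chair–chair transition state of the E alkenes; C4 by α-face methylation anti to the C10 methyl group; C7 by axial SeO2 hydroxylation then Mitsunobu inversion; 13E from the olefination.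
6. Helpers removed on the way: dioxolane at C13, auxiliary ester, C3 ketone, C15 silyl ether.

Key step: step 6

Assumption: the (1S,2R,5S) auxiliary is taken to shield the face of the chelated C4 radical that would lead to the antipodal decalin (π-stacking model of 8-phenylmenthyl esters), so that the 5α-H, 10β-CH3 series results; if the sense were opposite, the (1R,2S,5R) alcohol would be used in step 4.

**Route**

Step 1
Reactants: 1 (E)-geranylacetone
Product: 2 2-[(3E)-4,8-dimethylnona-3,7-dien-1-yl]-2-methyl-1,3-dioxolane
Conditions: ethylene glycol, PPTS (cat.), benzene, reflux, Dean–Stark trap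
Reagents that add atoms: ethylene glycol OCCO
Why: Acid-catalysed ketalisation with azeotropic removal of water masks the methyl ketone (the later C13) against the strong bases of step 5, while the weak acid leaves the two trisubstituted alkenes untouched.

Step 2
Reactants: 2 2-[(3E)-4,8-dimethylnona-3,7-dien-1-yl]-2-methyl-1,3-dioxolane
Product: 3 (2E,6E)-2,6-dimethyl-9-(2-methyl-1,3-dioxolan-2-yl)nona-2,6-dien-1-ol
Conditions: SeO2 (0.3 equiv), t-BuOOH (3 equiv), salicylic acid (cat.), CH2Cl2, 0 °C to rt, stopped at partial conversion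
Reagents that add atoms: tert-butyl hydroperoxide CC(C)(C)OO
Why: SeO2 allylic hydroxylation (ene reaction followed by [2,3]-sigmatropic shift) should attack the more accessible terminal isopropylidene group and, as is general for this reagent, oxidise its E methyl group, giving the E allylic alcohol whose CH2OH becomes C1.

Step 3
Reactants: 3 (2E,6E)-2,6-dimethyl-9-(2-methyl-1,3-dioxolan-2-yl)nona-2,6-dien-1-ol
Product: 4 2-[(3E,7E)-9-bromo-4,8-dimethylnona-3,7-dien-1-yl]-2-methyl-1,3-dioxolane
Conditions: CBr4, PPh3, 2,6-lutidine, CH2Cl2, 0 °C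
Reagents that add atoms: tetrabromomethane BrC(Br)(Br)Br
Why: The Appel reaction turns the primary allylic alcohol into the bromide by SN2 displacement on the oxyphosphonium ion under buffered, near-neutral conditions, so neither allylic transposition nor ketal loss is expected.

Step 4
Reactants: 5 (1S,2R,5S)-(+)-8-phenylmenthol
Product: 6 (1S,2R,5S)-8-phenylmenthyl 3-oxobutanoate
Conditions: 2,2,6-trimethyl-4H-1,3-dioxin-4-one, xylene, 140 °C
Reagents that add atoms: 2,2,6-trimethyl-4H-1,3-dioxin-4-one CC1=CC(=O)OC(C)(C)O1
Why: Thermolysis of the dioxinone releases acetylketene by retro-hetero-Diels–Alder reaction, and the hindered secondary alcohol adds to it to give the acetoacetate (acetoacetylation) while acetone distils off.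

Step 5
Reactants: 6 (1S,2R,5S)-8-phenylmenthyl 3-oxobutanoate; 4 2-[(3E,7E)-9-bromo-4,8-dimethylnona-3,7-dien-1-yl]-2-methyl-1,3-dioxolane
Product: 8 (1S,2R,5S)-8-phenylmenthyl (6E,10E)-6,10-dimethyl-13-(2-methyl-1,3-dioxolan-2-yl)-3-oxotrideca-6,10-dienoate, via dianion 7 (not isolated)
Conditions: NaH, THF, 0 °C; n-BuLi, 0 °C; then 4, 0 °C; H2O quench
Reagents that add atoms: none
Why: In this γ-alkylation of an acetoacetate dianion the more basic terminal carbanion of 7 displaces the primary allylic bromide by SN2 reaction, which forms the C1–C2 bond and leaves both E alkenes as they are.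

Step 6
Reactants: 8 (1S,2R,5S)-8-phenylmenthyl (6E,10E)-6,10-dimethyl-13-(2-methyl-1,3-dioxolan-2-yl)-3-oxotrideca-6,10-dienoate
Product: 9 (1S,2R,5S)-8-phenylmenthyl 13,13-(ethylenedioxy)-3-oxo-14,15,18-trinorlabd-8(17)-en-19-oate (5α-H; 9α-H; 10β-CH3; ester on the α face of C4 and epimerisable there)
Conditions: Mn(OAc)3 (2.2 equiv), Cu(OAc)2 (1.0 equiv), Yb(OTf)3 (1.0 equiv), 4 Å molecular sieves, degassed CF3CH2OH, −5 to 0 °C
Reagents that add atoms: none
Why: Mn(OAc)3 oxidises the Yb(OTf)3-chelated enolate of the β-keto ester to an electrophilic radical at C4, which adds to C5 of the C5=C10 alkene; the tertiary C10 radical then adds to C9 of the C8=C9 alkene, which closes ring B through the C9–C10 bond, and the tertiary C8 radical is taken up by Cu(OAc)2 as an alkyl species of trivalent copper that loses a hydrogen of the C17 methyl group, the radical counterpart of the proton loss that ends the biosynthesis of labda-8(17)-enes. The closest known reaction type is the Mn(OAc)3/Cu(OAc)2 oxidative free-radical cyclisation of unsaturated β-keto esters, in its lanthanide-triflate-promoted form with 8-phenylmenthyl esters. Ring A closes in the 6-endo-trig mode and ring B likewise in the 6-endo-trig mode, in each case because the alkene carbon that a 5-exo attack would have to reach bears a methyl group and the endo attack gives a tertiary radical. C5, C10 and C9 are set relative to one another by the chair–chair transition state of the E,E-diene (trans ring fusion, H-5 and H-9 anti to the C10 methyl group, side chain equatorial), and their absolute sense is set in the first ring closure by the phenyl group of the auxiliary, which is expected to cover one face of the chelated radical so that C5 bonds to the other; C4 remains epimerisable and is fixed in step 10. The step needs ring B to close faster than the C10 radical is oxidised and needs the exocyclic rather than an endocyclic alkene: the intramolecular 6-endo addition to an electron-rich trisubstituted alkene with only one equivalent of Cu(OAc)2 serves the first, and the preference of the alkylcopper intermediate for syn elimination towards the unhindered methyl group serves the second. The dioxolane should survive because the medium is kept free of water and the ketal carbon cannot reach either alkene in a favourable ring size.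

Step 7
Reactants: 9 (1S,2R,5S)-8-phenylmenthyl 13,13-(ethylenedioxy)-3-oxo-14,15,18-trinorlabd-8(17)-en-19-oate
Product: 10 methyl 13,13-(ethylenedioxy)-3-oxo-14,15,18-trinorlabd-8(17)-en-19-oate
Conditions: MeOH (large excess), DMAP (0.3 equiv), toluene, sealed tube, 110 °C
Reagents that add atoms: methanol CO
Why: A β-keto ester with an α hydrogen exchanges its alkoxy group through an α-oxoketene (DMAP-assisted transesterification of β-keto esters), so the hindered auxiliary should leave under neutral conditions that an ordinary ester at this position would resist, and it is recovered as 5.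

Step 8
Reactants: 10 methyl 13,13-(ethylenedioxy)-3-oxo-14,15,18-trinorlabd-8(17)-en-19-oate
Product: 11 methyl 13,13-(ethylenedioxy)-3β-hydroxy-14,15,18-trinorlabd-8(17)-en-19-oate
Conditions: NaBH4, MeOH, 0 °C
Reagents that add atoms: none
Why: NaBH4 reduction of the C3 ketone, expected by axial hydride delivery from the α face to give the 3β-alcohol, prepares the removal of the C3 oxygen; the configurations at C3 and C4 are of no consequence because both carbons become trigonal in step 9.

Step 9
Reactants: 11 methyl 13,13-(ethylenedioxy)-3β-hydroxy-14,15,18-trinorlabd-8(17)-en-19-oate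
Product: 13 methyl 13,13-(ethylenedioxy)-14,15,18-trinorlabda-3,8(17)-dien-19-oate, via mesylate 12 (not isolated)
Conditions: MsCl, Et3N, CH2Cl2, 0 °C; then DBU, rt to 40 °C
Reagents that add atoms: methanesulfonyl chloride CS(=O)(=O)Cl (its mesyl group is present in 12 only)
Why: Mesylation and base-induced E1cB elimination through the ester enolate should give the conjugated C3=C4 ester (dehydration of a β-hydroxy ester), which removes the C3 oxygen that served as the radical-activating group.

Step 10
Reactants: 13 methyl 13,13-(ethylenedioxy)-14,15,18-trinorlabda-3,8(17)-dien-19-oate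
Product: 15 methyl 13,13-(ethylenedioxy)-14,15-dinorlabd-8(17)-en-19-oate, via lithium enolate 14 (not isolated)
Conditions: Li (2.5 equiv), t-BuOH (1 equiv), NH3(l)/THF, −78 °C; then MeI (excess), −78 to −33 °C
Reagents that add atoms: iodomethane CI
Why: Dissolving-metal reductive alkylation of the α,β-unsaturated ester (Birch-type conditions) delivers a hydrogen to C3 and the ester enolate 14, which MeI should methylate from the α face, away from the axial C10 methyl group that is 1,3-diaxial to the β face of C4, so that C4 is set with the methyl group α and the ester β (axial).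

Step 11
Reactants: 15 methyl 13,13-(ethylenedioxy)-14,15-dinorlabd-8(17)-en-19-oate
Product: 16 methyl 13-oxo-14,15-dinorlabd-8(17)-en-19-oate
Conditions: PPTS, acetone/H2O, 60 °C
Reagents that add atoms: water O
Why: Acid-catalysed ketal hydrolysis frees the C13 methyl ketone under conditions too mild to isomerise the exocyclic alkene or to touch the hindered ester.

Step 12
Reactants: 16 methyl 13-oxo-14,15-dinorlabd-8(17)-en-19-oate
Product: 17 15-ethyl 19-methyl labda-8(17),13E-diene-15,19-dioate
Conditions: triethyl phosphonoacetate, NaH, THF, 0 °C to reflux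
Reagents that add atoms: triethyl phosphonoacetate CCOC(=O)CP(=O)(OCC)OCC
Why: The Horner–Wadsworth–Emmons reaction of the methyl ketone should give mainly the E trisubstituted enoate, because the reversible addition places the ester trans to the larger CH2 chain, and the minor Z isomer is removed by chromatography; the neopentyl C19 ester is inert.

Step 13
Reactants: 17 15-ethyl 19-methyl labda-8(17),13E-diene-15,19-dioate
Product: 18 15-ethyl 19-methyl 7α-hydroxylabda-8(17),13E-diene-15,19-dioate
Conditions: SeO2 (0.5 equiv), t-BuOOH (2 equiv), CH2Cl2, rt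
Reagents that add atoms: tert-butyl hydroperoxide CC(C)(C)OO
Why: SeO2 allylic hydroxylation of the 1,1-disubstituted alkene (ene reaction at C17 with removal of the axial H-7, then [2,3]-sigmatropic shift) should return the exocyclic alkene with the new oxygen delivered axially, that is 7α, while the electron-poor enoate alkene and the tertiary allylic C9–H are expected not to react.

Step 14
Reactants: 18 15-ethyl 19-methyl 7α-hydroxylabda-8(17),13E-diene-15,19-dioate
Product: 19 methyl 7α,15-dihydroxylabda-8(17),13E-dien-19-oate
Conditions: i-Bu2AlH (3.5 equiv), CH2Cl2, −78 °C; aqueous Rochelle salt work-up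
Reagents that add atoms: none
Why: i-Bu2AlH reduction at low temperature should convert the unhindered conjugated ethyl ester into the primary allylic alcohol by 1,2-reduction without touching the alkene geometry, the axial neopentyl methyl ester at C4 being far too hindered to compete.

Step 15
Reactants: 19 methyl 7α,15-dihydroxylabda-8(17),13E-dien-19-oate
Product: 20 methyl 15-(tert-butyldimethylsilyloxy)-7α-hydroxylabda-8(17),13E-dien-19-oate
Conditions: TBSCl (1.1 equiv), imidazole, CH2Cl2, 0 °C
Reagents that add atoms: tert-butyldimethylsilyl chloride CC(C)(C)[Si](C)(C)Cl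
Why: Silylation with TBSCl and imidazole is selective for the primary allylic alcohol over the hindered axial secondary C7 alcohol (chemoselective silyl ether protection).

Step 16
Reactants: 20 methyl 15-(tert-butyldimethylsilyloxy)-7α-hydroxylabda-8(17),13E-dien-19-oate
Product: 21 methyl 7β-acetoxy-15-(tert-butyldimethylsilyloxy)labda-8(17),13E-dien-19-oate
Conditions: PPh3, DIAD, AcOH, toluene, 0 °C to rt
Reagents that add atoms: acetic acid CC(=O)O
Why: The Mitsunobu reaction displaces the activated axial 7α-oxygen by acetate in an SN2 process with inversion, which sets the equatorial 7β-acetate of the target and installs the acetyl group in the same operation.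

Step 17
Reactants: 21 methyl 7β-acetoxy-15-(tert-butyldimethylsilyloxy)labda-8(17),13E-dien-19-oate
Product: 22 methyl 7β-acetoxy-15-hydroxylabda-8(17),13E-dien-19-oate (target)
Conditions: HF·pyridine, THF/pyridine, 0 °C
Reagents that add atoms: none
Why: Fluoride-mediated cleavage of the primary silyl ether (desilylation) under buffered conditions frees the C15 alcohol without loss of the C7 acetate or the C19 ester.

**Compound list**

1 | (E)-geranylacetone, (5E)-6,10-dimethylundeca-5,9-dien-2-one | CC(C)=CCC/C(C)=C/CCC(C)=O | starting material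
2 | 2-[(3E)-4,8-dimethylnona-3,7-dien-1-yl]-2-methyl-1,3-dioxolane | CC(C)=CCC/C(C)=C/CCC1(C)OCCO1 | intermediate
3 | (2E,6E)-2,6-dimethyl-9-(2-methyl-1,3-dioxolan-2-yl)nona-2,6-dien-1-ol | OC/C(C)=C/CC/C(C)=C/CCC1(C)OCCO1 | intermediate
4 | 2-[(3E,7E)-9-bromo-4,8-dimethylnona-3,7-dien-1-yl]-2-methyl-1,3-dioxolane | BrC/C(C)=C/CC/C(C)=C/CCC1(C)OCCO1 | intermediate
5 | (1S,2R,5S)-(+)-8-phenylmenthol, (1S,2R,5S)-5-methyl-2-(2-phenylpropan-2-yl)cyclohexan-1-ol | O[C@H]1C[C@@H](C)CC[C@@H]1C(C)(C)c1ccccc1 | starting material
6 | (1S,2R,5S)-8-phenylmenthyl 3-oxobutanoate | CC(=O)CC(=O)O[C@H]1C[C@@H](C)CC[C@@H]1C(C)(C)c1ccccc1 | intermediate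
7 | sodium lithium dianion (dienolate) of 6 | [Na+].[Li+].C=C([O-])C=C([O-])O[C@H]1C[C@@H](C)CC[C@@H]1C(C)(C)c1ccccc1 | intermediate (not isolated)
8 | (1S,2R,5S)-8-phenylmenthyl (6E,10E)-6,10-dimethyl-13-(2-methyl-1,3-dioxolan-2-yl)-3-oxotrideca-6,10-dienoate | O=C(CC(=O)CC/C(C)=C/CC/C(C)=C/CCC1(C)OCCO1)O[C@H]1C[C@@H](C)CC[C@@H]1C(C)(C)c1ccccc1 | intermediate
9 | (1S,2R,5S)-8-phenylmenthyl 13,13-(ethylenedioxy)-3-oxo-14,15,18-trinorlabd-8(17)-en-19-oate (5α-H, 9α-H, 10β-CH3, ester α at C4) | C=C1CC[C@@H]2[C@](C)(CCC(=O)[C@H]2C(=O)O[C@H]3C[C@@H](C)CC[C@@H]3C(C)(C)c3ccccc3)[C@H]1CCC4(C)OCCO4 | intermediate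
10 | methyl 13,13-(ethylenedioxy)-3-oxo-14,15,18-trinorlabd-8(17)-en-19-oate | C=C1CC[C@@H]2[C@](C)(CCC(=O)[C@H]2C(=O)OC)[C@H]1CCC3(C)OCCO3 | intermediate
11 | methyl 13,13-(ethylenedioxy)-3β-hydroxy-14,15,18-trinorlabd-8(17)-en-19-oate | C=C1CC[C@@H]2[C@](C)(CC[C@H](O)[C@H]2C(=O)OC)[C@H]1CCC3(C)OCCO3 | intermediate
12 | methyl 13,13-(ethylenedioxy)-3β-(methanesulfonyloxy)-14,15,18-trinorlabd-8(17)-en-19-oate | C=C1CC[C@@H]2[C@](C)(CC[C@H](OS(C)(=O)=O)[C@H]2C(=O)OC)[C@H]1CCC3(C)OCCO3 | intermediate (not isolated)
13 | methyl 13,13-(ethylenedioxy)-14,15,18-trinorlabda-3,8(17)-dien-19-oate | C=C1CC[C@@H]2[C@](C)(CCC=C2C(=O)OC)[C@H]1CCC3(C)OCCO3 | intermediate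
14 | lithium ester enolate (C4=C19) of methyl 13,13-(ethylenedioxy)-14,15,18-trinorlabd-8(17)-en-19-oate | [Li+].C=C1CC[C@@H]2[C@](C)(CCCC2=C([O-])OC)[C@H]1CCC3(C)OCCO3 | intermediate (not isolated)
15 | methyl 13,13-(ethylenedioxy)-14,15-dinorlabd-8(17)-en-19-oate (4α-CH3, 4β-CO2CH3) | C=C1CC[C@@H]2[C@](C)(CCC[C@]2(C)C(=O)OC)[C@H]1CCC3(C)OCCO3 | intermediate
16 | methyl 13-oxo-14,15-dinorlabd-8(17)-en-19-oate | C=C1CC[C@@H]2[C@](C)(CCC[C@]2(C)C(=O)OC)[C@H]1CCC(C)=O | intermediate
17 | 15-ethyl 19-methyl labda-8(17),13E-diene-15,19-dioate | C=C1CC[C@@H]2[C@](C)(CCC[C@]2(C)C(=O)OC)[C@H]1CC/C(C)=C/C(=O)OCC | intermediate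
18 | 15-ethyl 19-methyl 7α-hydroxylabda-8(17),13E-diene-15,19-dioate | C=C1[C@H](O)C[C@@H]2[C@](C)(CCC[C@]2(C)C(=O)OC)[C@H]1CC/C(C)=C/C(=O)OCC | intermediate
19 | methyl 7α,15-dihydroxylabda-8(17),13E-dien-19-oate | C=C1[C@H](O)C[C@@H]2[C@](C)(CCC[C@]2(C)C(=O)OC)[C@H]1CC/C(C)=C/CO | intermediate
20 | methyl 15-(tert-butyldimethylsilyloxy)-7α-hydroxylabda-8(17),13E-dien-19-oate | C=C1[C@H](O)C[C@@H]2[C@](C)(CCC[C@]2(C)C(=O)OC)[C@H]1CC/C(C)=C/CO[Si](C)(C)C(C)(C)C | intermediate
21 | methyl 7β-acetoxy-15-(tert-butyldimethylsilyloxy)labda-8(17),13E-dien-19-oate | C=C1[C@@H](OC(C)=O)C[C@@H]2[C@](C)(CCC[C@]2(C)C(=O)OC)[C@H]1CC/C(C)=C/CO[Si](C)(C)C(C)(C)C | intermediate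
22 | methyl 7β-acetoxy-15-hydroxylabda-8(17),13E-dien-19-oate | C=C1[C@@H](OC(C)=O)C[C@@H]2[C@](C)(CCC[C@]2(C)C(=O)OC)[C@H]1CC/C(C)=C/CO | target

**Step count**

Total: 17 steps. Longest linear sequence: 16 steps (steps 1–3 and 5–17 from 1); step 4 is a one-step branch from 5.

**Steps most likely to fail, with fallbacks**

Step 6. What may go wrong is insufficient discrimination between the two faces of the C4 radical by the auxiliary in the first ring closure, which would give the two antipodal decalins as a mixture of diastereomeric esters. The fallback takes the absolute configuration from a resolution instead of from the cyclisation. It sets out from 4: alkylation of the sodium lithium dianion of methyl acetoacetate with 4 should give methyl (6E,10E)-6,10-dimethyl-13-(2-methyl-1,3-dioxolan-2-yl)-3-oxotrideca-6,10-dienoate F1. Cyclisation of F1 with Mn(OAc)3 and Cu(OAc)2 in degassed ethanol, without auxiliary or Lewis acid, should give racemic methyl 13,13-(ethylenedioxy)-3-oxo-14,15,18-trinorlabd-8(17)-en-19-oate F2. DMAP-catalysed ester exchange of F2 with 5 in refluxing toluene, with the methanol taken up by molecular sieves, should give 9 together with its diastereomer, (1S,2R,5S)-8-phenylmenthyl 13,13-(ethylenedioxy)-3-oxo-14,15,18-trinor-ent-labd-8(17)-en-19-oate F3. The two are separated by chromatography or crystallisation, and the route is rejoined at 9.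

Step 10. What may go wrong is protonation of the enolate before it is methylated, over-reduction of the ester by the dissolving metal, or methylation from the β face. The fallback methylates at the β-keto ester stage and removes the C3 oxygen by a radical deoxygenation. It sets out from 10: C-methylation with K2CO3 and MeI in acetone should give methyl 13,13-(ethylenedioxy)-3-oxo-14,15-dinorlabd-8(17)-en-19-oate F4, again by attack anti to the C10 methyl group. NaBH4 in methanol should give methyl 13,13-(ethylenedioxy)-3β-hydroxy-14,15-dinorlabd-8(17)-en-19-oate F5. Phenyl chlorothionoformate with DMAP and pyridine should give methyl 13,13-(ethylenedioxy)-3β-(phenoxythiocarbonyloxy)-14,15-dinorlabd-8(17)-en-19-oate F6. Barton–McCombie reduction of F6 with Bu3SnH and AIBN in toluene at 110 °C should give 15, where the route is rejoined.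

Step 16. What may go wrong is attack of acetate at C17 with allylic shift (SN2' pathway), or elimination of the oxyphosphonium ion to a diene, in place of direct displacement at C7. The fallback inverts C7 by oxidation and reduction. It sets out from 20: oxidation with Dess–Martin periodinane should give methyl 15-(tert-butyldimethylsilyloxy)-7-oxolabda-8(17),13E-dien-19-oate F7. Luche reduction of F7 (NaBH4, CeCl3·7H2O, MeOH, −78 °C), with axial hydride delivery from the α face, should give methyl 15-(tert-butyldimethylsilyloxy)-7β-hydroxylabda-8(17),13E-dien-19-oate F8. Acetylation of F8 with Ac2O, DMAP and pyridine should give 21, where the route is rejoined.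

**Further compounds**

F1 | step 6 | methyl (6E,10E)-6,10-dimethyl-13-(2-methyl-1,3-dioxolan-2-yl)-3-oxotrideca-6,10-dienoate | COC(=O)CC(=O)CC/C(C)=C/CC/C(C)=C/CCC1(C)OCCO1
F2 | step 6 | racemic methyl 13,13-(ethylenedioxy)-3-oxo-14,15,18-trinorlabd-8(17)-en-19-oate (10 and its enantiomer, 1:1) | C=C1CC[C@@H]2[C@](C)(CCC(=O)[C@H]2C(=O)OC)[C@H]1CCC3(C)OCCO3.C=C1CC[C@H]2[C@@](C)(CCC(=O)[C@@H]2C(=O)OC)[C@@H]1CCC3(C)OCCO3
F3 | step 6 | (1S,2R,5S)-8-phenylmenthyl 13,13-(ethylenedioxy)-3-oxo-14,15,18-trinor-ent-labd-8(17)-en-19-oate | C=C1CC[C@H]2[C@@](C)(CCC(=O)[C@@H]2C(=O)O[C@H]3C[C@@H](C)CC[C@@H]3C(C)(C)c3ccccc3)[C@@H]1CCC4(C)OCCO4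
F4 | step 10 | methyl 13,13-(ethylenedioxy)-3-oxo-14,15-dinorlabd-8(17)-en-19-oate | C=C1CC[C@@H]2[C@](C)(CCC(=O)[C@]2(C)C(=O)OC)[C@H]1CCC3(C)OCCO3
F5 | step 10 | methyl 13,13-(ethylenedioxy)-3β-hydroxy-14,15-dinorlabd-8(17)-en-19-oate | C=C1CC[C@@H]2[C@](C)(CC[C@H](O)[C@]2(C)C(=O)OC)[C@H]1CCC3(C)OCCO3
F6 | step 10 | methyl 13,13-(ethylenedioxy)-3β-(phenoxythiocarbonyloxy)-14,15-dinorlabd-8(17)-en-19-oate | C=C1CC[C@@H]2[C@](C)(CC[C@H](OC(=S)Oc3ccccc3)[C@]2(C)C(=O)OC)[C@H]1CCC4(C)OCCO4
F7 | step 16 | methyl 15-(tert-butyldimethylsilyloxy)-7-oxolabda-8(17),13E-dien-19-oate | C=C1C(=O)C[C@@H]2[C@](C)(CCC[C@]2(C)C(=O)OC)[C@H]1CC/C(C)=C/CO[Si](C)(C)C(C)(C)C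
F8 | step 16 | methyl 15-(tert-butyldimethylsilyloxy)-7β-hydroxylabda-8(17),13E-dien-19-oate | C=C1[C@@H](O)C[C@@H]2[C@](C)(CCC[C@]2(C)C(=O)OC)[C@H]1CC/C(C)=C/CO[Si](C)(C)C(C)(C)C
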